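**Retrosynthetic overview**

1. The target comes from its heptaacetate 42, made by Heck coupling at C6–Br of ring 1 with 4-acetoxystyrene; the methyl ethers are cleaved before the stilbene exists, because a stilbene beside these electron-rich rings would cyclise under acid.
2. The dihydrofuran of ring 2 comes from ionisation of the C2' methyl ether and capture of the cation by a phenol of the new resorcinol (trans).
3. The benzo ring of ring 2 (C3a', C4', C5', C6', C7', C7a') comes from benzannulation of cyclobutenone 19 with siloxyalkyne 31. The feature used is that this ring is a resorcinol whose oxygens at C4' and C7a' flank C3a' (which carries C3'), while C6', para to C3a', is bonded to C3 of ring 1.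
4. Cyclobutenone 19 comes from the ring-1 alkyne and dichloroketene; ring 1 comes from an Evans aldol ((S)-auxiliary, sets C3) of an arylacetyl imide made from 1 with 4-methoxybenzaldehyde, then cationic closure (sets C2 trans).
5. Siloxyalkyne 31 comes from the mirror-image Evans aldol ((R)-auxiliary, sets C3') of 3,5-dimethoxyphenylacetic acid, then ester-to-ynolate rearrangement and O-silylation. Ring order: dihydrofuran of ring 1, cyclobutenone, benzo ring of ring 2, dihydrofuran of ring 2.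

Key step: step 18

Assumption: ring 1 is the dihydrobenzofuran that carries the styryl group (O1, C2–C7a) and ring 2 the other one (primed atoms); the SMILES defines both rings as trans with configuration 2S,3S,2'S,3'S; compounds 1, 7, 10, 20, 21 and 41 are taken as commercial.

**Route**

Step 1
Reactants: 1 4-bromo-2,6-dimethoxybenzaldehyde
Product: 2 4-bromo-2-hydroxy-6-methoxybenzaldehyde
Conditions: BCl3 (1.1 equiv), CH2Cl2, −78 → 0 °C; aq. HCl
Reagents that add atoms: none
Why: Lewis-acid ether cleavage directed by chelation, in which boron bridges the formyl oxygen and one ortho-methoxy oxygen so that only that methyl group is lost and the resulting aryloxyboron chelate shields the second methoxy group.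

Step 2
Reactants: 2 4-bromo-2-hydroxy-6-methoxybenzaldehyde
Product: 3 4-bromo-2-methoxy-6-(methoxymethoxy)benzaldehyde
Conditions: MeOCH2Cl, i-Pr2NEt, CH2Cl2, 0 °C → rt
Reagents that add atoms: chloromethyl methyl ether, COCCl
Why: O-alkylation of the phenol (Williamson type) installs an acetal that should tolerate the strong bases of steps 3 to 6 and leave in the acid step that closes ring 1.

Step 3
Reactants: 3 4-bromo-2-methoxy-6-(methoxymethoxy)benzaldehyde
Product: 5 2-[4-bromo-2-methoxy-6-(methoxymethoxy)phenyl]acetonitrile, via formamide 4 (not isolated)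
Conditions: TosMIC, KOt-Bu, DME, −40 °C → rt; then MeOH, reflux
Reagents that add atoms: 4-toluenesulfonylmethyl isocyanide (TosMIC), Cc1ccc(cc1)S(=O)(=O)C[N+]#[C-]
Why: van Leusen reductive cyanation, in which the TosMIC anion adds to the aldehyde, the oxazoline anion opens to the N-formyl enamine 4, and methanolysis removes the formyl group and expels sulfinate to give the nitrile homologated by one carbon.

Step 4
Reactants: 5 2-[4-bromo-2-methoxy-6-(methoxymethoxy)phenyl]acetonitrile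
Product: 6 2-[4-bromo-2-methoxy-6-(methoxymethoxy)phenyl]acetic acid
Conditions: KOH, EtOH–H2O, reflux; then cold 1 M HCl to pH 3
Reagents that add atoms: potassium hydroxide, [K+].[OH-]; water, O
Why: base hydrolysis of the nitrile through the amide, to which the acetal and the aryl bromide are inert, followed by a brief cold acidification that should not touch the acetal.

Step 5
Reactants: 6 2-[4-bromo-2-methoxy-6-(methoxymethoxy)phenyl]acetic acid; 7 (4S)-4-benzyl-1,3-oxazolidin-2-one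
Product: 9 (4S)-4-benzyl-3-{2-[4-bromo-2-methoxy-6-(methoxymethoxy)phenyl]acetyl}-1,3-oxazolidin-2-one, via mixed anhydride 8 (not isolated)
Conditions: t-BuCOCl, Et3N, THF, −20 °C; then LiCl, 7, −20 °C → rt
Reagents that add atoms: none
Why: N-acylation of the oxazolidinone by the mixed pivalic anhydride under LiCl–amine activation, which needs no alkyllithium and so leaves the aryl bromide alone.

Step 6
Reactants: 9 (4S)-4-benzyl-3-{2-[4-bromo-2-methoxy-6-(methoxymethoxy)phenyl]acetyl}-1,3-oxazolidin-2-one; 10 4-methoxybenzaldehyde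
Product: 12 (4S)-4-benzyl-3-{(2S,3S)-2-[4-bromo-2-methoxy-6-(methoxymethoxy)phenyl]-3-hydroxy-3-(4-methoxyphenyl)propanoyl}-1,3-oxazolidin-2-one, via boron enolate 11 (not isolated)
Conditions: n-Bu2BOTf, i-Pr2NEt, CH2Cl2, 0 °C; 10, −78 → 0 °C; pH 7 buffer, MeOH, H2O2
Reagents that add atoms: none
Why: Evans syn aldol, in which the Z boron enolate reacts through a Zimmerman–Traxler chair on the face away from the benzyl group of the (S)-auxiliary, setting the aryl-bearing carbon (the later C3) as S together with the carbinol centre (S, erased in step 7).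

Step 7
Reactants: 12 (4S)-4-benzyl-3-{(2S,3S)-2-[4-bromo-2-methoxy-6-(methoxymethoxy)phenyl]-3-hydroxy-3-(4-methoxyphenyl)propanoyl}-1,3-oxazolidin-2-one
Product: 14 (4S)-4-benzyl-3-[(2S,3S)-6-bromo-4-methoxy-2-(4-methoxyphenyl)-2,3-dihydro-1-benzofuran-3-carbonyl]-1,3-oxazolidin-2-one, via phenol 13 (not isolated)
Conditions: CF3CO2H (10 vol%), CH2Cl2, 0 °C → rt
Reagents that add atoms: none
Why: acid cleaves the acetal and ionises the 4-methoxybenzylic alcohol, and the ortho phenol captures the cation (5-exo-tet mode) to close the dihydrofuran of ring 1, with C3 untouched and C2 settling trans to the C3 acyl group (2S) because the benzylic C2–O bond ionises reversibly under the acid (thermodynamic control).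

Step 8
Reactants: 14 (4S)-4-benzyl-3-[(2S,3S)-6-bromo-4-methoxy-2-(4-methoxyphenyl)-2,3-dihydro-1-benzofuran-3-carbonyl]-1,3-oxazolidin-2-one
Product: 15 [(2S,3R)-6-bromo-4-methoxy-2-(4-methoxyphenyl)-2,3-dihydro-1-benzofuran-3-yl]methanol
Conditions: LiBH4, H2O (1 equiv), Et2O–THF, 0 °C
Reagents that add atoms: none
Why: hydride reduction at the exocyclic imide carbonyl releases the auxiliary and gives the primary alcohol without touching either stereocentre or the aryl bromide (the descriptor at C3 changes only through priorities).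

Step 9
Reactants: 15 [(2S,3R)-6-bromo-4-methoxy-2-(4-methoxyphenyl)-2,3-dihydro-1-benzofuran-3-yl]methanol
Product: 16 (2S,3S)-6-bromo-4-methoxy-2-(4-methoxyphenyl)-2,3-dihydro-1-benzofuran-3-carbaldehyde
Conditions: Dess–Martin periodinane, CH2Cl2, 0 °C → rt
Reagents that add atoms: none
Why: Dess–Martin oxidation under near-neutral conditions, where the only enolisable position is C3 and its epimer would be the less stable cis isomer.

Step 10
Reactants: 16 (2S,3S)-6-bromo-4-methoxy-2-(4-methoxyphenyl)-2,3-dihydro-1-benzofuran-3-carbaldehyde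
Product: 17 (2S,3S)-6-bromo-3-ethynyl-4-methoxy-2-(4-methoxyphenyl)-2,3-dihydro-1-benzofuran
Conditions: MeC(O)C(N2)P(O)(OMe)2, K2CO3, MeOH, 0 °C → rt
Reagents that add atoms: dimethyl (1-diazo-2-oxopropyl)phosphonate, CC(=O)C(=[N+]=[N-])P(=O)(OC)OC
Why: Seyferth–Gilbert homologation in its Ohira–Bestmann form, where enolisation at C3 under carbonate can only return the more stable trans aldehyde since C2 is fixed, and ring opening by β-elimination would be the reverse of a disfavoured 5-endo-trig closure.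

Step 11
Reactants: 17 (2S,3S)-6-bromo-3-ethynyl-4-methoxy-2-(4-methoxyphenyl)-2,3-dihydro-1-benzofuran
Product: 18 3-[(2S,3R)-6-bromo-4-methoxy-2-(4-methoxyphenyl)-2,3-dihydro-1-benzofuran-3-yl]-4,4-dichlorocyclobut-2-en-1-one
Conditions: Cl3CCOCl, Zn–Cu couple, Et2O–DME, rt
Reagents that add atoms: trichloroacetyl chloride, ClC(=O)C(Cl)(Cl)Cl
Why: (2+2) cycloaddition of dichloroketene, made in the flask by zinc dechlorination of the acid chloride, to the terminal alkyne, in which the unsubstituted alkyne carbon bonds to the ketene carbonyl carbon so that ring 1 ends up at C3 of the cyclobutenone.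

Step 12
Reactants: 18 3-[(2S,3R)-6-bromo-4-methoxy-2-(4-methoxyphenyl)-2,3-dihydro-1-benzofuran-3-yl]-4,4-dichlorocyclobut-2-en-1-one
Product: 19 3-[(2S,3S)-6-bromo-4-methoxy-2-(4-methoxyphenyl)-2,3-dihydro-1-benzofuran-3-yl]cyclobut-2-en-1-one
Conditions: Zn, AcOH, TMEDA, EtOH, 0 °C → rt
Reagents that add atoms: none
Why: zinc reduction removes both α-chlorine atoms through zinc enolates protonated by acetic acid, the standard route to 3-substituted cyclobutenones, and the aryl bromide is inert to zinc under these buffered conditions.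

Step 13
Reactants: 20 2-(3,5-dimethoxyphenyl)acetic acid; 21 (4R)-4-benzyl-1,3-oxazolidin-2-one
Product: 23 (4R)-4-benzyl-3-[2-(3,5-dimethoxyphenyl)acetyl]-1,3-oxazolidin-2-one, via mixed anhydride 22 (not isolated)
Conditions: t-BuCOCl, Et3N, THF, −20 °C; then LiCl, 21, −20 °C → rt
Reagents that add atoms: none
Why: N-acylation of the oxazolidinone by the mixed pivalic anhydride, as in step 5.

Step 14
Reactants: 23 (4R)-4-benzyl-3-[2-(3,5-dimethoxyphenyl)acetyl]-1,3-oxazolidin-2-one; 10 4-methoxybenzaldehyde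
Product: 25 (4R)-4-benzyl-3-[(2R,3R)-2-(3,5-dimethoxyphenyl)-3-hydroxy-3-(4-methoxyphenyl)propanoyl]-1,3-oxazolidin-2-one, via boron enolate 24 (not isolated)
Conditions: n-Bu2BOTf, i-Pr2NEt, CH2Cl2, 0 °C; 10, −78 → 0 °C; pH 7 buffer, MeOH, H2O2
Reagents that add atoms: none
Why: Evans syn aldol with the enantiomeric auxiliary, whose benzyl group now blocks the other enolate face and sets the aryl-bearing carbon as R (the arrangement that is 3'S in the target) together with the carbinol carbon (R, the later C2', whose configuration is not needed).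

Step 15
Reactants: 25 (4R)-4-benzyl-3-[(2R,3R)-2-(3,5-dimethoxyphenyl)-3-hydroxy-3-(4-methoxyphenyl)propanoyl]-1,3-oxazolidin-2-one
Product: 27 (2R,3R)-2-(3,5-dimethoxyphenyl)-3-hydroxy-3-(4-methoxyphenyl)propanoic acid, via peroxycarboxylate 26 (not isolated)
Conditions: LiOH, H2O2, THF–H2O, 0 °C; Na2SO3; 1 M HCl
Reagents that add atoms: hydrogen peroxide, OO
Why: hydroperoxide anion attacks the exocyclic carbonyl selectively and is too weakly basic to epimerise the benzylic α-carbon, and sulfite then reduces the peroxy acid salt 26.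

Step 16
Reactants: 27 (2R,3R)-2-(3,5-dimethoxyphenyl)-3-hydroxy-3-(4-methoxyphenyl)propanoic acid
Product: 28 methyl (2R,3R)-2-(3,5-dimethoxyphenyl)-3-methoxy-3-(4-methoxyphenyl)propanoate
Conditions: Me3OBF4 (excess), 1,8-bis(dimethylamino)naphthalene, 4 Å MS, CH2Cl2, rt
Reagents that add atoms: trimethyloxonium tetrafluoroborate, C[O+](C)C.F[B-](F)(F)F
Why: O-methylation by the Meerwein salt turns the carboxylate into the methyl ester and the benzylic alcohol into its methyl ether in one operation, under weakly basic non-nucleophilic conditions that should allow neither retro-aldol cleavage nor epimerisation.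

Step 17
Reactants: 28 methyl (2R,3R)-2-(3,5-dimethoxyphenyl)-3-methoxy-3-(4-methoxyphenyl)propanoate
Product: 31 {[(3S,4R)-3-(3,5-dimethoxyphenyl)-4-methoxy-4-(4-methoxyphenyl)but-1-yn-1-yl]oxy}tri(propan-2-yl)silane, via dibromoenolate 29 (not isolated), via ynolate 30 (not isolated)
Conditions: CH2Br2, lithium 2,2,6,6-tetramethylpiperidide, THF, −78 °C; 28; LiN(SiMe3)2, −78 → −20 °C; t-BuLi (2 equiv), −78 → 0 °C; i-Pr3SiCl, −78 °C → rt
Reagents that add atoms: dibromomethane, BrCBr; chlorotri(propan-2-yl)silane, CC(C)[Si](Cl)(C(C)C)C(C)C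
Why: Kowalski ynolate formation, in which LiCHBr2 adds to the ester with loss of methoxide, the dibromo ketone is held as its enolate 29, bromine–lithium exchange triggers the carbenoid 1,2-shift in which the C3' carbon migrates with retention to give ynolate 30, and the bulky silyl chloride reacts at oxygen.

Step 18
Reactants: 19 3-[(2S,3S)-6-bromo-4-methoxy-2-(4-methoxyphenyl)-2,3-dihydro-1-benzofuran-3-yl]cyclobut-2-en-1-one; 31 {[(3S,4R)-3-(3,5-dimethoxyphenyl)-4-methoxy-4-(4-methoxyphenyl)but-1-yn-1-yl]oxy}tri(propan-2-yl)silane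
Product: 36 5-[(2S,3S)-6-bromo-4-methoxy-2-(4-methoxyphenyl)-2,3-dihydro-1-benzofuran-3-yl]-2-[(1S,2R)-1-(3,5-dimethoxyphenyl)-2-methoxy-2-(4-methoxyphenyl)ethyl]-3-{[tri(propan-2-yl)silyl]oxy}phenol, via vinylketene 32 (not isolated), via vinylcyclobutenone 33 (not isolated), via dienylketene 34 (not isolated), via cyclohexadienone 35 (not isolated)
Conditions: 31 (1.3 equiv), toluene, 80 °C then 110 °C, sealed tube, argon
Reagents that add atoms: none
Why: On heating, cyclobutenone 19 undergoes 4π-electrocyclic ring opening to vinylketene 32; the nucleophilic alkyne carbon of ynol ether 31 (β to the silyloxy group, the one carrying the C3' chain) attacks the ketene carbonyl carbon in a regiospecific (2+2) cycloaddition that forms C3a'–C4' and C7'–C7a' and gives vinylcyclobutenone 33, which opens (4π) to dienylketene 34. The benzo ring of ring 2 is then closed by a thermal 6π-electrocyclisation (disrotatory, six-membered) that re-forms C4'–C5' and gives cyclohexadienone 35, and enolisation delivers phenol 36. The closest known reaction type is this one itself, the Danheiser benzannulation of a cyclobutenone with a trialkylsilyloxyalkyne to a resorcinol monosilyl ether. No stereocentre is formed; C2, C3, C3' and C2' lie on substituents outside the reacting π-system and the medium is neutral, so they should be carried through unchanged. The only selectivity needed is regiochemical and it is secured by the polarity of the two partners, which places the C3' chain between the hydroxyl carbon C4' and the silyloxy carbon C7a' and leaves ring 1 para to it at C6', with no isomer possible. The small excess of 31 is meant to intercept the vinylketene before it can dimerise or acylate the product phenol.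

Step 19
Reactants: 36 5-[(2S,3S)-6-bromo-4-methoxy-2-(4-methoxyphenyl)-2,3-dihydro-1-benzofuran-3-yl]-2-[(1S,2R)-1-(3,5-dimethoxyphenyl)-2-methoxy-2-(4-methoxyphenyl)ethyl]-3-{[tri(propan-2-yl)silyl]oxy}phenol
Product: 38 (2S,3S)-6-[(2S,3S)-6-bromo-4-methoxy-2-(4-methoxyphenyl)-2,3-dihydro-1-benzofuran-3-yl]-3-(3,5-dimethoxyphenyl)-2-(4-methoxyphenyl)-2,3-dihydro-1-benzofuran-4-ol, via resorcinol 37 (not isolated)
Conditions: n-Bu4NF, AcOH, THF, 0 °C; solvent exchange; CF3CO2H (5 vol%), CH2Cl2, 0 °C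
Reagents that add atoms: none
Why: buffered fluoride removes the silyl group, then acid ionises the 4-methoxybenzylic methyl ether at C2' and either of the two equivalent phenols flanking C3a' captures the cation (5-exo-tet mode) to close the dihydrofuran of ring 2, with C2' set trans to the C3' aryl group (2'S) under thermodynamic control by reversible ionisation, whichever C2' epimer enters.

Step 20
Reactants: 38 (2S,3S)-6-[(2S,3S)-6-bromo-4-methoxy-2-(4-methoxyphenyl)-2,3-dihydro-1-benzofuran-3-yl]-3-(3,5-dimethoxyphenyl)-2-(4-methoxyphenyl)-2,3-dihydro-1-benzofuran-4-ol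
Product: 39 (2S,3S)-6-bromo-3-[(2S,3S)-3-(3,5-dihydroxyphenyl)-4-hydroxy-2-(4-hydroxyphenyl)-2,3-dihydro-1-benzofuran-6-yl]-2-(4-hydroxyphenyl)-2,3-dihydro-1-benzofuran-4-ol
Conditions: BBr3 (excess), CH2Cl2, −78 °C → rt; MeOH–H2O, 0 °C
Reagents that add atoms: none
Why: Lewis-acid cleavage of the five aryl methyl ethers, placed before the stilbene is introduced, where any opening of the benzylic C–O bonds of the two dihydrofurans is reversible and should return the more stable trans rings.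

Step 21
Reactants: 39 (2S,3S)-6-bromo-3-[(2S,3S)-3-(3,5-dihydroxyphenyl)-4-hydroxy-2-(4-hydroxyphenyl)-2,3-dihydro-1-benzofuran-6-yl]-2-(4-hydroxyphenyl)-2,3-dihydro-1-benzofuran-4-ol
Product: 40 hexaacetate of 39 (all six phenols as acetates)
Conditions: Ac2O, pyridine, DMAP (cat.), rt
Reagents that add atoms: acetic anhydride, CC(=O)OC(C)=O
Why: nucleophile-catalysed acylation caps all six phenols so that the aryl bromide enters the coupling as an electron-poorer, non-acidic and oxidation-stable partner.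

Step 22
Reactants: 40 hexaacetate of 39; 41 4-ethenylphenyl acetate
Product: 42 heptaacetate of the target (E-stilbene)
Conditions: Pd(OAc)2 (cat.), P(o-tol)3, Et3N, DMF, 100 °C
Reagents that add atoms: none
Why: Heck reaction, in which oxidative addition of the unhindered aryl bromide to zerovalent palladium, syn insertion of the styrene at its terminal carbon and syn β-hydride elimination give the E-stilbene.

Step 23
Reactants: 42 heptaacetate of the target
Product: 43 (2S,3S)-3-[(2S,3S)-3-(3,5-dihydroxyphenyl)-4-hydroxy-2-(4-hydroxyphenyl)-2,3-dihydro-1-benzofuran-6-yl]-2-(4-hydroxyphenyl)-6-[(E)-2-(4-hydroxyphenyl)ethenyl]-2,3-dihydro-1-benzofuran-4-ol (CNP0248228.2)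
Conditions: K2CO3 (cat.), MeOH–THF, 0 °C → rt, argon; then AcOH
Reagents that add atoms: none
Why: base-catalysed transesterification of the seven aryl acetates with methanol under argon, mild enough to leave the stilbene and both dihydrofurans unchanged.

**Compound list**

1 | 4-bromo-2,6-dimethoxybenzaldehyde | COc1cc(Br)cc(OC)c1C=O | starting material
2 | 4-bromo-2-hydroxy-6-methoxybenzaldehyde | COc1cc(Br)cc(O)c1C=O | intermediate
3 | 4-bromo-2-methoxy-6-(methoxymethoxy)benzaldehyde | COCOc1cc(Br)cc(OC)c1C=O | intermediate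
4 | N-{2-[4-bromo-2-methoxy-6-(methoxymethoxy)phenyl]-1-(4-methylbenzenesulfonyl)ethenyl}formamide (alkene geometry open) | COCOc1cc(Br)cc(OC)c1C=C(NC=O)S(=O)(=O)c1ccc(C)cc1 | intermediate
5 | 2-[4-bromo-2-methoxy-6-(methoxymethoxy)phenyl]acetonitrile | COCOc1cc(Br)cc(OC)c1CC#N | intermediate
6 | 2-[4-bromo-2-methoxy-6-(methoxymethoxy)phenyl]acetic acid | COCOc1cc(Br)cc(OC)c1CC(=O)O | intermediate
7 | (4S)-4-benzyl-1,3-oxazolidin-2-one | O=C1OC[C@H](Cc2ccccc2)N1 | starting material
8 | 2-[4-bromo-2-methoxy-6-(methoxymethoxy)phenyl]acetic 2,2-dimethylpropanoic anhydride | COCOc1cc(Br)cc(OC)c1CC(=O)OC(=O)C(C)(C)C | intermediate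
9 | (4S)-4-benzyl-3-{2-[4-bromo-2-methoxy-6-(methoxymethoxy)phenyl]acetyl}-1,3-oxazolidin-2-one | COCOc1cc(Br)cc(OC)c1CC(=O)N1[C@@H](Cc2ccccc2)COC1=O | intermediate
10 | 4-methoxybenzaldehyde | COc1ccc(C=O)cc1 | starting material
11 | (Z)-dibutylboron enolate of 9 | COCOc1cc(Br)cc(OC)c1/C=C(\OB(CCCC)CCCC)N1[C@@H](Cc2ccccc2)COC1=O | intermediate
12 | (4S)-4-benzyl-3-{(2S,3S)-2-[4-bromo-2-methoxy-6-(methoxymethoxy)phenyl]-3-hydroxy-3-(4-methoxyphenyl)propanoyl}-1,3-oxazolidin-2-one | COCOc1cc(Br)cc(OC)c1[C@H](C(=O)N1[C@@H](Cc2ccccc2)COC1=O)[C@H](O)c1ccc(OC)cc1 | intermediate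
13 | (4S)-4-benzyl-3-[(2S,3S)-2-(4-bromo-2-hydroxy-6-methoxyphenyl)-3-hydroxy-3-(4-methoxyphenyl)propanoyl]-1,3-oxazolidin-2-one | Oc1cc(Br)cc(OC)c1[C@H](C(=O)N1[C@@H](Cc2ccccc2)COC1=O)[C@H](O)c1ccc(OC)cc1 | intermediate
14 | (4S)-4-benzyl-3-[(2S,3S)-6-bromo-4-methoxy-2-(4-methoxyphenyl)-2,3-dihydro-1-benzofuran-3-carbonyl]-1,3-oxazolidin-2-one | Brc1cc(OC)c2c(c1)O[C@H](c1ccc(OC)cc1)[C@H]2C(=O)N1[C@@H](Cc3ccccc3)COC1=O | intermediate
15 | [(2S,3R)-6-bromo-4-methoxy-2-(4-methoxyphenyl)-2,3-dihydro-1-benzofuran-3-yl]methanol | Brc1cc(OC)c2c(c1)O[C@H](c1ccc(OC)cc1)[C@H]2CO | intermediate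
16 | (2S,3S)-6-bromo-4-methoxy-2-(4-methoxyphenyl)-2,3-dihydro-1-benzofuran-3-carbaldehyde | Brc1cc(OC)c2c(c1)O[C@H](c1ccc(OC)cc1)[C@H]2C=O | intermediate
17 | (2S,3S)-6-bromo-3-ethynyl-4-methoxy-2-(4-methoxyphenyl)-2,3-dihydro-1-benzofuran | Brc1cc(OC)c2c(c1)O[C@H](c1ccc(OC)cc1)[C@H]2C#C | intermediate
18 | 3-[(2S,3R)-6-bromo-4-methoxy-2-(4-methoxyphenyl)-2,3-dihydro-1-benzofuran-3-yl]-4,4-dichlorocyclobut-2-en-1-one | Brc1cc(OC)c2c(c1)O[C@H](c1ccc(OC)cc1)[C@H]2C1=CC(=O)C1(Cl)Cl | intermediate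
19 | 3-[(2S,3S)-6-bromo-4-methoxy-2-(4-methoxyphenyl)-2,3-dihydro-1-benzofuran-3-yl]cyclobut-2-en-1-one | Brc1cc(OC)c2c(c1)O[C@H](c1ccc(OC)cc1)[C@H]2C1=CC(=O)C1 | intermediate
20 | 2-(3,5-dimethoxyphenyl)acetic acid | COc1cc(CC(=O)O)cc(OC)c1 | starting material
21 | (4R)-4-benzyl-1,3-oxazolidin-2-one | O=C1OC[C@@H](Cc2ccccc2)N1 | starting material
22 | 2-(3,5-dimethoxyphenyl)acetic 2,2-dimethylpropanoic anhydride | COc1cc(CC(=O)OC(=O)C(C)(C)C)cc(OC)c1 | intermediate
23 | (4R)-4-benzyl-3-[2-(3,5-dimethoxyphenyl)acetyl]-1,3-oxazolidin-2-one | COc1cc(CC(=O)N2[C@H](Cc3ccccc3)COC2=O)cc(OC)c1 | intermediate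
24 | (Z)-dibutylboron enolate of 23 | COc1cc(/C=C(\OB(CCCC)CCCC)N2[C@H](Cc3ccccc3)COC2=O)cc(OC)c1 | intermediate
25 | (4R)-4-benzyl-3-[(2R,3R)-2-(3,5-dimethoxyphenyl)-3-hydroxy-3-(4-methoxyphenyl)propanoyl]-1,3-oxazolidin-2-one | COc1cc(cc(OC)c1)[C@@H](C(=O)N1[C@H](Cc2ccccc2)COC1=O)[C@@H](O)c1ccc(OC)cc1 | intermediate
26 | lithium (2R,3R)-2-(3,5-dimethoxyphenyl)-3-hydroxy-3-(4-methoxyphenyl)propaneperoxoate | COc1cc(cc(OC)c1)[C@@H](C(=O)O[O-])[C@@H](O)c1ccc(OC)cc1.[Li+] | intermediate
27 | (2R,3R)-2-(3,5-dimethoxyphenyl)-3-hydroxy-3-(4-methoxyphenyl)propanoic acid | COc1cc(cc(OC)c1)[C@@H](C(=O)O)[C@@H](O)c1ccc(OC)cc1 | intermediate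
28 | methyl (2R,3R)-2-(3,5-dimethoxyphenyl)-3-methoxy-3-(4-methoxyphenyl)propanoate | COc1cc(cc(OC)c1)[C@@H](C(=O)OC)[C@@H](OC)c1ccc(OC)cc1 | intermediate
29 | lithium (3R,4R)-1,1-dibromo-3-(3,5-dimethoxyphenyl)-4-methoxy-4-(4-methoxyphenyl)but-1-en-2-olate | [Li+].[O-]C(=C(Br)Br)[C@H](c1cc(OC)cc(OC)c1)[C@@H](OC)c1ccc(OC)cc1 | intermediate
30 | lithium (3S,4R)-3-(3,5-dimethoxyphenyl)-4-methoxy-4-(4-methoxyphenyl)but-1-yn-1-olate | [Li+].[O-]C#C[C@H](c1cc(OC)cc(OC)c1)[C@@H](OC)c1ccc(OC)cc1 | intermediate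
31 | {[(3S,4R)-3-(3,5-dimethoxyphenyl)-4-methoxy-4-(4-methoxyphenyl)but-1-yn-1-yl]oxy}tri(propan-2-yl)silane | CC(C)[Si](C(C)C)(C(C)C)OC#C[C@H](c1cc(OC)cc(OC)c1)[C@@H](OC)c1ccc(OC)cc1 | intermediate
32 | 3-[(2S,3S)-6-bromo-4-methoxy-2-(4-methoxyphenyl)-2,3-dihydro-1-benzofuran-3-yl]buta-1,3-dien-1-one | Brc1cc(OC)c2c(c1)O[C@H](c1ccc(OC)cc1)[C@H]2C(=C)C=C=O | intermediate
33 | 4-{1-[(2S,3S)-6-bromo-4-methoxy-2-(4-methoxyphenyl)-2,3-dihydro-1-benzofuran-3-yl]ethenyl}-2-[(1S,2R)-1-(3,5-dimethoxyphenyl)-2-methoxy-2-(4-methoxyphenyl)ethyl]-3-{[tri(propan-2-yl)silyl]oxy}cyclobut-2-en-1-one (both C4 epimers) | Brc1cc(OC)c2c(c1)O[C@H](c1ccc(OC)cc1)[C@H]2C(=C)C1C(=O)C([C@H](c3cc(OC)cc(OC)c3)[C@@H](OC)c3ccc(OC)cc3)=C1O[Si](C(C)C)(C(C)C)C(C)C | intermediate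
34 | (3E)-5-[(2S,3S)-6-bromo-4-methoxy-2-(4-methoxyphenyl)-2,3-dihydro-1-benzofuran-3-yl]-2-[(1S,2R)-1-(3,5-dimethoxyphenyl)-2-methoxy-2-(4-methoxyphenyl)ethyl]-3-{[tri(propan-2-yl)silyl]oxy}hexa-1,3,5-trien-1-one | Brc1cc(OC)c2c(c1)O[C@H](c1ccc(OC)cc1)[C@H]2C(=C)/C=C(/O[Si](C(C)C)(C(C)C)C(C)C)C([C@H](c1cc(OC)cc(OC)c1)[C@@H](OC)c1ccc(OC)cc1)=C=O | intermediate
35 | 5-[(2S,3S)-6-bromo-4-methoxy-2-(4-methoxyphenyl)-2,3-dihydro-1-benzofuran-3-yl]-2-[(1S,2R)-1-(3,5-dimethoxyphenyl)-2-methoxy-2-(4-methoxyphenyl)ethyl]-3-{[tri(propan-2-yl)silyl]oxy}cyclohexa-2,4-dien-1-one | Brc1cc(OC)c2c(c1)O[C@H](c1ccc(OC)cc1)[C@H]2C1=CC(O[Si](C(C)C)(C(C)C)C(C)C)=C([C@H](c3cc(OC)cc(OC)c3)[C@@H](OC)c3ccc(OC)cc3)C(=O)C1 | intermediate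
36 | 5-[(2S,3S)-6-bromo-4-methoxy-2-(4-methoxyphenyl)-2,3-dihydro-1-benzofuran-3-yl]-2-[(1S,2R)-1-(3,5-dimethoxyphenyl)-2-methoxy-2-(4-methoxyphenyl)ethyl]-3-{[tri(propan-2-yl)silyl]oxy}phenol | Brc1cc(OC)c2c(c1)O[C@H](c1ccc(OC)cc1)[C@H]2c1cc(O)c([C@H](c2cc(OC)cc(OC)c2)[C@@H](OC)c2ccc(OC)cc2)c(O[Si](C(C)C)(C(C)C)C(C)C)c1 | intermediate
37 | 5-[(2S,3S)-6-bromo-4-methoxy-2-(4-methoxyphenyl)-2,3-dihydro-1-benzofuran-3-yl]-2-[(1S,2R)-1-(3,5-dimethoxyphenyl)-2-methoxy-2-(4-methoxyphenyl)ethyl]benzene-1,3-diol | Brc1cc(OC)c2c(c1)O[C@H](c1ccc(OC)cc1)[C@H]2c1cc(O)c([C@H](c2cc(OC)cc(OC)c2)[C@@H](OC)c2ccc(OC)cc2)c(O)c1 | intermediate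
38 | (2S,3S)-6-[(2S,3S)-6-bromo-4-methoxy-2-(4-methoxyphenyl)-2,3-dihydro-1-benzofuran-3-yl]-3-(3,5-dimethoxyphenyl)-2-(4-methoxyphenyl)-2,3-dihydro-1-benzofuran-4-ol | Brc1cc(OC)c2c(c1)O[C@H](c1ccc(OC)cc1)[C@H]2c1cc(O)c2c(c1)O[C@H](c1ccc(OC)cc1)[C@H]2c1cc(OC)cc(OC)c1 | intermediate
39 | (2S,3S)-6-bromo-3-[(2S,3S)-3-(3,5-dihydroxyphenyl)-4-hydroxy-2-(4-hydroxyphenyl)-2,3-dihydro-1-benzofuran-6-yl]-2-(4-hydroxyphenyl)-2,3-dihydro-1-benzofuran-4-ol | Brc1cc(O)c2c(c1)O[C@H](c1ccc(O)cc1)[C@H]2c1cc(O)c2c(c1)O[C@H](c1ccc(O)cc1)[C@H]2c1cc(O)cc(O)c1 | intermediate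
40 | hexaacetate of 39 (all six phenols as acetates) | Brc1cc(OC(C)=O)c2c(c1)O[C@H](c1ccc(OC(C)=O)cc1)[C@H]2c1cc(OC(C)=O)c2c(c1)O[C@H](c1ccc(OC(C)=O)cc1)[C@H]2c1cc(OC(C)=O)cc(OC(C)=O)c1 | intermediate
41 | 4-ethenylphenyl acetate (4-acetoxystyrene) | CC(=O)Oc1ccc(C=C)cc1 | starting material
42 | heptaacetate of the target (E-stilbene, all seven phenols as acetates) | CC(=O)Oc1ccc(/C=C/c2cc(OC(C)=O)c3c(c2)O[C@H](c2ccc(OC(C)=O)cc2)[C@H]3c2cc(OC(C)=O)c3c(c2)O[C@H](c2ccc(OC(C)=O)cc2)[C@H]3c2cc(OC(C)=O)cc(OC(C)=O)c2)cc1 | intermediate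
43 | (2S,3S)-3-[(2S,3S)-3-(3,5-dihydroxyphenyl)-4-hydroxy-2-(4-hydroxyphenyl)-2,3-dihydro-1-benzofuran-6-yl]-2-(4-hydroxyphenyl)-6-[(E)-2-(4-hydroxyphenyl)ethenyl]-2,3-dihydro-1-benzofuran-4-ol (CNP0248228.2) | Oc1ccc(/C=C/c2cc(O)c3c(c2)O[C@H](c2ccc(O)cc2)[C@H]3c2cc(O)c3c(c2)O[C@H](c2ccc(O)cc2)[C@H]3c2cc(O)cc(O)c2)cc1 | target

**Step count and risks**

Total step count: 23. Longest linear sequence: 18 steps (steps 1–12, then 18–23); steps 13–17 form the five-step branch to the siloxyalkyne.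

The three steps most likely to fail:

Step 18 (key step). The ketene–alkyne (2+2) cycloaddition may be slowed by the branched C3' substituent on the attacking alkyne carbon. The vinylketene would then be lost by dimerisation, by acylation of the product phenol, or by slow decomposition of the cyclobutenone on prolonged heating. The fallback generates the same vinylketene irreversibly at room temperature, without the cyclobutenone. It sets out from alkyne 17. Markovnikov hydromethoxycarbonylation (Pd(OAc)2, 2-pyridyldiphenylphosphine, MeSO3H, CO, MeOH) gives the 2-substituted methyl acrylate F1. LiOH gives the acrylic acid F2, and (COCl)2 followed by CH2N2 gives the diazo ketone F3. Irradiation of F3 in the presence of an excess of 31 triggers a Wolff rearrangement to vinylketene 32 (the photochemical variant of the same benzannulation), and brief warming completes the cascade. The fallback comes back to the route at 36.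

Step 17. LiCHBr2 or the amide bases may abstract the benzylic α-proton of ester 28 in competition with carbonyl addition, which would erode the C3' configuration or cause β-elimination of methoxide. The fallback sets out from 28 and avoids strong base while a carbonyl group is present. Reduction with i-Bu2AlH at −78 °C gives the aldehyde F4. CBr4 and PPh3 give the dibromoalkene F5, and n-BuLi converts it into the terminal alkyne F6 (Corey–Fuchs sequence). Deprotonation with LiN(SiMe3)2 and oxidation of the lithium acetylide with LiOOt-Bu give ynolate 30, which is silylated with i-Pr3SiOTf. The fallback comes back to the route at 31.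

Step 19. The C2' cation may lose the C3' proton (elimination to a triarylethene) or be captured by a neighbouring arene faster than by the phenol. The fallback sets out from 36, which is desilylated (n-Bu4NF, AcOH) to 37, and 37 is isolated. BBr3 then cleaves all six methyl ethers, the benzylic one as the benzylic bromide F7. On NaHCO3 work-up F7 loses HBr to the para-quinone methide F8, to which the neighbouring phenol adds (5-exo-trig) to close ring 2 trans. The fallback comes back to the route at 39, so step 20 is not needed.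

**Further compounds**

F1 | step 18 | methyl 2-[(2S,3R)-6-bromo-4-methoxy-2-(4-methoxyphenyl)-2,3-dihydro-1-benzofuran-3-yl]prop-2-enoate | Brc1cc(OC)c2c(c1)O[C@H](c1ccc(OC)cc1)[C@H]2C(=C)C(=O)OC
F2 | step 18 | 2-[(2S,3R)-6-bromo-4-methoxy-2-(4-methoxyphenyl)-2,3-dihydro-1-benzofuran-3-yl]prop-2-enoic acid | Brc1cc(OC)c2c(c1)O[C@H](c1ccc(OC)cc1)[C@H]2C(=C)C(=O)O
F3 | step 18 | 3-[(2S,3R)-6-bromo-4-methoxy-2-(4-methoxyphenyl)-2,3-dihydro-1-benzofuran-3-yl]-1-diazobut-3-en-2-one | Brc1cc(OC)c2c(c1)O[C@H](c1ccc(OC)cc1)[C@H]2C(=C)C(=O)C=[N+]=[N-]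
F4 | step 17 | (2R,3R)-2-(3,5-dimethoxyphenyl)-3-methoxy-3-(4-methoxyphenyl)propanal | COc1cc(cc(OC)c1)[C@@H](C=O)[C@@H](OC)c1ccc(OC)cc1
F5 | step 17 | (3R,4R)-1,1-dibromo-3-(3,5-dimethoxyphenyl)-4-methoxy-4-(4-methoxyphenyl)but-1-ene | COc1cc(cc(OC)c1)[C@@H](C=C(Br)Br)[C@@H](OC)c1ccc(OC)cc1
F6 | step 17 | (3R,4R)-3-(3,5-dimethoxyphenyl)-4-methoxy-4-(4-methoxyphenyl)but-1-yne | COc1cc(cc(OC)c1)[C@@H](C#C)[C@@H](OC)c1ccc(OC)cc1
F7 | step 19 | benzylic bromide: 37 with all six methyl ethers cleaved and bromine at C2' (either epimer) | Brc1cc(O)c2c(c1)O[C@H](c1ccc(O)cc1)[C@H]2c1cc(O)c([C@H](c2cc(O)cc(O)c2)C(Br)c2ccc(O)cc2)c(O)c1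
F8 | step 19 | para-quinone methide formed from F7 by loss of HBr | Brc1cc(O)c2c(c1)O[C@H](c1ccc(O)cc1)[C@H]2c1cc(O)c([C@H](c2cc(O)cc(O)c2)C=C2C=CC(=O)C=C2)c(O)c1
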